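**Plan**

1. Retrosynthetic cuts, in order: the ArCH2–CH= bond and the vinylic C–CH3 bond (methylalumination of a terminal alkyne, then benzyl coupling); the prenyl C=C (cross-metathesis); the bond from each ketone carbon to its outer CH2 (propargyl and allyl additions, both ketones carried as carbinols); last, the two cyclopentane bonds CH2–CH2 and CH2–C(CH3)(acyl).
2. These two ring bonds form together in a formal (3+2) cycloaddition of ethynyltrimethylsilane with (1R,5S)-1,5-dimethylbicyclo[3.1.0]hexan-2-one. The enabling feature is the exocyclic cyclopropane bond C1–C6, held parallel to the π system of the C2 ketone; the cyclopentanone is a temporary ring that forces cis fusion.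
3. Forward order: cyclopentenone → cyclopropane-fused cyclopentanone → bicyclo[3.3.0]octanone (new carbocycle) → cleavage of the temporary ring between C=O and its CH2 to an acid and an aldehyde → propargyl lactone → lactol → allyl carbinol → union with the aryl part → prenyl group → diketone → free phenol.
4. Stereochemistry: a CBS reduction sets one carbinol centre; hydroxyl-directed cyclopropanation relays it to the first quaternary carbon; the cis ring fusion of the key step sets the second; syn-carboalumination gives the E alkene.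

Key step: step 4

Remark: the carbinol and lactol carbons created in steps 9, 10 and 11 are carried as epimer mixtures because each is later oxidised to a carbonyl group; their SMILES carry no descriptor at those atoms. 2,3-Dimethylcyclopent-2-en-1-one, ethynyltrimethylsilane and 4-methoxy-3-methylphenol are taken as purchasable.

**Step 1**
Reactants: 1 2,3-dimethylcyclopent-2-en-1-one
Product: 2 (1S)-2,3-dimethylcyclopent-2-en-1-ol
Conditions: (R)-2-methyl-CBS-oxazaborolidine (20 mol%), BH3·SMe2, THF, −20 °C
Reagents that add atoms: none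
Why: Corey–Bakshi–Shibata reduction, in which the tetrasubstituted alkenyl flank acts as the large group, so the (R)-catalyst should deliver hydride to the face that gives the (S)-allylic alcohol by 1,2-reduction.

**Step 2**
Reactants: 2 (1S)-2,3-dimethylcyclopent-2-en-1-ol
Product: 3 (1R,2S,5S)-1,5-dimethylbicyclo[3.1.0]hexan-2-ol
Conditions: Et2Zn, CH2I2, CH2Cl2, 0 °C to rt
Reagents that add atoms: diiodomethane, ICI
Why: Hydroxyl-directed Simmons–Smith cyclopropanation (Furukawa variant), in which the zinc alkoxide delivers the methylene to the electron-rich alkene on the face of the hydroxyl group and so sets both ring-fusion carbons from the carbinol centre.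

**Step 3**
Reactants: 3 (1R,2S,5S)-1,5-dimethylbicyclo[3.1.0]hexan-2-ol
Product: 4 (1R,5S)-1,5-dimethylbicyclo[3.1.0]hexan-2-one
Conditions: Dess–Martin periodinane, NaHCO3, CH2Cl2, 0 °C to rt
Reagents that add atoms: none
Why: Dess–Martin oxidation of a secondary cyclopropyl carbinol under buffered conditions should leave the three-membered ring and both quaternary centres untouched.

**Step 4**
Reactants: 4 (1R,5S)-1,5-dimethylbicyclo[3.1.0]hexan-2-one; 5 ethynyltrimethylsilane
Product: 6 (3aS,6aR)-3a,6a-dimethyl-6-(trimethylsilyl)-3,3a,4,6a-tetrahydropentalen-1(2H)-one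
Conditions: SmI2 (20 mol%), samarium powder (20 mol%), 5 (4 equiv), THF, 55 °C, sealed vessel
Reagents that add atoms: none
Why: Samarium diiodide transfers one electron reversibly to the C2 carbonyl of 4; in the rigid bicyclo[3.1.0]hexanone the exocyclic cyclopropane bond C1–C6 lies almost parallel to the ketyl π orbital whereas the ring-fusion bond C1–C5 lies near its nodal plane, so fragmentation should give the primary C6 radical and a trivalent samarium enolate across C1=C2. The radical adds to the unsubstituted terminus of 5 and the resulting α-silyl vinyl radical closes onto the enolate carbon C1 in a 5-exo-trig cyclisation; the new ketyl returns its electron to trivalent samarium, so divalent samarium turns over and samarium metal only restores catalyst lost to side reactions. The closest known reaction type is the samarium diiodide-catalysed radical-relay formal (3+2) cycloaddition of alkyl cyclopropyl ketones, bicyclic ones included, with terminal alkynes. The new quaternary stereocentre C6a is fixed by the existing quaternary centre C3a (C5 of 4, untouched), because the new five-membered ring can only close cis on the cyclopentanone. The step needs scission of the exocyclic and not the ring-fusion bond, secured by the orbital alignment described, and attack at the alkyne terminus, secured by the silyl group, which also keeps the extra substituent removable.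

**Step 5**
Reactants: 6 (3aS,6aR)-3a,6a-dimethyl-6-(trimethylsilyl)-3,3a,4,6a-tetrahydropentalen-1(2H)-one
Product: 7 (3aS,6aR)-3a,6a-dimethyl-3,3a,4,6a-tetrahydropentalen-1(2H)-one
Conditions: CF3CO2H, CH2Cl2, 0 °C to rt
Reagents that add atoms: none
Why: Protodesilylation of a vinylsilane by ipso protonation and loss of silicon from the β-silyl cation should leave the double bond in place, and the quaternary α-carbon prevents conjugation with the ketone.

**Step 6**
Reactants: 7 (3aS,6aR)-3a,6a-dimethyl-3,3a,4,6a-tetrahydropentalen-1(2H)-one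
Product: 8 (3aR,6aR)-3a,6a-dimethylhexahydropentalen-1(2H)-one
Conditions: H2 (1 atm), 10% Pd/C, EtOAc, rt
Reagents that add atoms: none
Why: Heterogeneous hydrogenation of the cis-disubstituted ring alkene should proceed without touching the ketone or either stereocentre.

**Step 7**
Reactants: 8 (3aR,6aR)-3a,6a-dimethylhexahydropentalen-1(2H)-one
Product: 9 {[(3aR,6aR)-3a,6a-dimethyl-3,3a,4,5,6,6a-hexahydropentalen-1-yl]oxy}trimethylsilane
Conditions: LiN(i-Pr)2, THF, −78 °C; then Me3SiCl, −78 to 0 °C
Reagents that add atoms: chlorotrimethylsilane, C[Si](C)(C)Cl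
Why: Only C2 carries α-hydrogens (C6a is quaternary), so enolisation and O-silylation should give a single regioisomeric silyl enol ether.

**Step 8**
Reactants: 9 {[(3aR,6aR)-3a,6a-dimethyl-3,3a,4,5,6,6a-hexahydropentalen-1-yl]oxy}trimethylsilane
Product: 11 (1R,2R)-1,2-dimethyl-2-(2-oxoethyl)cyclopentane-1-carboxylic acid, via silyl ester 10 (not isolated)
Conditions: O3, CH2Cl2, −78 °C; then Me2S, −78 °C to rt; aqueous work-up (pH 3)
Reagents that add atoms: ozone, [O-][O+]=O
Why: Ozonolysis of the silyl enol ether cuts the temporary ring between the former carbonyl carbon and its CH2, giving a silyl ester (hydrolysed on work-up) and an aldehyde, so the two ends are differentiated by oxidation level.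

**Step 9**
Reactants: 11 (1R,2R)-1,2-dimethyl-2-(2-oxoethyl)cyclopentane-1-carboxylic acid
Product: 13 (4aR,7aR)-4a,7a-dimethyl-3-(prop-2-yn-1-yl)hexahydrocyclopenta[c]pyran-1(3H)-one (both C3 epimers), via hydroxy acid 12 (not isolated)
Conditions: propargyl bromide, Zn dust, THF/sat. aq NH4Cl, 0 °C to rt; then 1 M HCl; p-TsOH (cat.), toluene, 40 °C
Reagents that add atoms: 3-bromoprop-1-yne, C#CCBr
Why: Barbier propargylation in aqueous medium tolerates the free acid and should give the homopropargylic alcohol, and the cis-disposed hydroxyalkyl and carboxyl arms then close to the six-membered lactone, which masks the acid.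

**Step 10**
Reactants: 13 (4aR,7aR)-4a,7a-dimethyl-3-(prop-2-yn-1-yl)hexahydrocyclopenta[c]pyran-1(3H)-one
Product: 14 (4aR,7aR)-4a,7a-dimethyl-3-(prop-2-yn-1-yl)octahydrocyclopenta[c]pyran-1-ol (epimer mixture)
Conditions: i-Bu2AlH (1.2 equiv), CH2Cl2, −78 °C; aq. potassium sodium tartrate
Reagents that add atoms: none
Why: Partial reduction of a lactone with diisobutylaluminium hydride should stop at the lactol because the aluminium hemiacetal is stable at low temperature, all the more at this hindered carbonyl.

**Step 11**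
Reactants: 14 (4aR,7aR)-4a,7a-dimethyl-3-(prop-2-yn-1-yl)octahydrocyclopenta[c]pyran-1-ol
Product: 15 1-[(1R,2R)-2-(2-hydroxypent-4-yn-1-yl)-1,2-dimethylcyclopentyl]but-3-en-1-ol (both carbinol carbons as epimer mixtures)
Conditions: CH2=CHCH2MgBr (4 equiv), THF, 0 °C to rt; aq. NH4Cl
Reagents that add atoms: allylmagnesium bromide, C=CC[Mg]Br
Why: Grignard addition to the open hydroxy aldehyde form of the lactol should succeed because allylmagnesium bromide adds readily to hindered neopentyl aldehydes; the excess is consumed by the O–H and alkyne C–H acids.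

**Step 12**
Reactants: 16 4-methoxy-3-methylphenol
Product: 17 triisopropyl(4-methoxy-3-methylphenoxy)silane
Conditions: i-Pr3SiCl, imidazole, DMF, rt
Reagents that add atoms: chlorotriisopropylsilane, CC(C)[Si](Cl)(C(C)C)C(C)C
Why: Standard silylation of a phenol gives a bulky aryl silyl ether that should survive organolithium, organoaluminium, metathesis and oxidation conditions.

**Step 13**
Reactants: 17 triisopropyl(4-methoxy-3-methylphenoxy)silane
Product: 19 [2-methoxy-3-methyl-5-(triisopropylsilyloxy)phenyl]methanol, via aryllithium 18 (not isolated)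
Conditions: n-BuLi, TMEDA, Et2O, 0 °C to rt; then (CH2O)n, −78 °C to rt; aq. NH4Cl
Reagents that add atoms: formaldehyde (as paraformaldehyde), C=O
Why: Directed ortho-metalation should occur at the only free position next to the methoxy group, since the bulky silyloxy group shields its own neighbours, and the aryllithium is trapped by formaldehyde.

**Step 14**
Reactants: 19 [2-methoxy-3-methyl-5-(triisopropylsilyloxy)phenyl]methanol
Product: 20 [3-(chloromethyl)-4-methoxy-5-methylphenoxy]triisopropylsilane
Conditions: SOCl2, Et3N, CH2Cl2, 0 °C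
Reagents that add atoms: thionyl chloride, O=S(Cl)Cl
Why: Chlorination of an electron-rich benzylic alcohol through its chlorosulfite should be fast under buffered conditions that spare the aryl silyl ether.

**Step 15**
Reactants: 15 1-[(1R,2R)-2-(2-hydroxypent-4-yn-1-yl)-1,2-dimethylcyclopentyl]but-3-en-1-ol; 20 [3-(chloromethyl)-4-methoxy-5-methylphenoxy]triisopropylsilane
Product: 22 1-[(1R,2R)-2-{(4E)-2-hydroxy-6-[2-methoxy-3-methyl-5-(triisopropylsilyloxy)phenyl]-4-methylhex-4-en-1-yl}-1,2-dimethylcyclopentyl]but-3-en-1-ol, via alkenylalane 21 (not isolated)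
Conditions: AlMe3 (5 equiv), Cp2ZrCl2 (25 mol%), CH2Cl2, 0 °C to rt; then 20, Pd(PPh3)4 (5 mol%), THF, rt
Reagents that add atoms: trimethylaluminium, C[Al](C)C
Why: Zirconium-catalysed syn-methylalumination of the terminal alkyne (methyl to the internal carbon) gives the (E)-alkenylalane, which should couple with the benzylic chloride under zerovalent palladium catalysis with retention of geometry (Negishi carboalumination and coupling); the monosubstituted alkene is far less reactive toward methylalumination.

**Step 16**
Reactants: 22 1-[(1R,2R)-2-{(4E)-2-hydroxy-6-[2-methoxy-3-methyl-5-(triisopropylsilyloxy)phenyl]-4-methylhex-4-en-1-yl}-1,2-dimethylcyclopentyl]but-3-en-1-ol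
Product: 23 1-[(1R,2R)-2-{(4E)-2-hydroxy-6-[2-methoxy-3-methyl-5-(triisopropylsilyloxy)phenyl]-4-methylhex-4-en-1-yl}-1,2-dimethylcyclopentyl]-4-methylpent-3-en-1-ol
Conditions: 2-methylbut-2-ene (large excess), second-generation Grubbs catalyst (H2IMes)(PCy3)Cl2Ru=CHPh (5 mol%), CH2Cl2, 40 °C
Reagents that add atoms: 2-methylbut-2-ene, CC=C(C)C
Why: Olefin cross-metathesis of the terminal alkene with excess 2-methylbut-2-ene should convert the allyl group into a prenyl group, while the trisubstituted chain alkene does not engage.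

**Step 17**
Reactants: 23 1-[(1R,2R)-2-{(4E)-2-hydroxy-6-[2-methoxy-3-methyl-5-(triisopropylsilyloxy)phenyl]-4-methylhex-4-en-1-yl}-1,2-dimethylcyclopentyl]-4-methylpent-3-en-1-ol
Product: 24 (4E)-1-[(1R,2R)-1,2-dimethyl-2-(4-methylpent-3-enoyl)cyclopentyl]-6-[2-methoxy-3-methyl-5-(triisopropylsilyloxy)phenyl]-4-methylhex-4-en-2-one
Conditions: Dess–Martin periodinane (3 equiv), NaHCO3, CH2Cl2, 0 °C to rt
Reagents that add atoms: none
Why: Dess–Martin oxidation converts both secondary alcohols into ketones under buffered, non-basic conditions that should not move either β,γ double bond into conjugation and also removes the two undefined carbinol centres.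

**Step 18**
Reactants: 24 (4E)-1-[(1R,2R)-1,2-dimethyl-2-(4-methylpent-3-enoyl)cyclopentyl]-6-[2-methoxy-3-methyl-5-(triisopropylsilyloxy)phenyl]-4-methylhex-4-en-2-one
Product: 25 (4E)-1-[(1R,2R)-1,2-dimethyl-2-(4-methylpent-3-enoyl)cyclopentyl]-6-(5-hydroxy-2-methoxy-3-methylphenyl)-4-methylhex-4-en-2-one
Conditions: Bu4NF, AcOH (1:1), THF, 0 °C
Reagents that add atoms: none
Why: Fluoride cleavage of the aryl silyl ether, buffered with acetic acid, should free the phenol without enolising the 1,5-diketone or the β,γ-unsaturated ketones.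

**Compound list**

1 | 2,3-dimethylcyclopent-2-en-1-one | CC1=C(C)C(=O)CC1 | starting material
2 | (1S)-2,3-dimethylcyclopent-2-en-1-ol | O[C@H]1CCC(C)=C1C | intermediate
3 | (1R,2S,5S)-1,5-dimethylbicyclo[3.1.0]hexan-2-ol | C1C[C@@]2(C)C[C@@]2(C)[C@H]1O | intermediate
4 | (1R,5S)-1,5-dimethylbicyclo[3.1.0]hexan-2-one | C1C[C@@]2(C)C[C@@]2(C)C1=O | intermediate
5 | ethynyltrimethylsilane | C#C[Si](C)(C)C | starting material
6 | (3aS,6aR)-3a,6a-dimethyl-6-(trimethylsilyl)-3,3a,4,6a-tetrahydropentalen-1(2H)-one | C1C[C@@]2(C)CC=C([Si](C)(C)C)[C@@]2(C)C1=O | intermediate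
7 | (3aS,6aR)-3a,6a-dimethyl-3,3a,4,6a-tetrahydropentalen-1(2H)-one | C1C[C@@]2(C)CC=C[C@@]2(C)C1=O | intermediate
8 | (3aR,6aR)-3a,6a-dimethylhexahydropentalen-1(2H)-one | C1C[C@@]2(C)CCC[C@@]2(C)C1=O | intermediate
9 | {[(3aR,6aR)-3a,6a-dimethyl-3,3a,4,5,6,6a-hexahydropentalen-1-yl]oxy}trimethylsilane | C1[C@@]2(C)CCC[C@@]2(C)C(O[Si](C)(C)C)=C1 | intermediate
10 | trimethylsilyl (1R,2R)-1,2-dimethyl-2-(2-oxoethyl)cyclopentane-1-carboxylate | O=CC[C@@]1(C)CCC[C@@]1(C)C(=O)O[Si](C)(C)C | intermediate (not isolated)
11 | (1R,2R)-1,2-dimethyl-2-(2-oxoethyl)cyclopentane-1-carboxylic acid | O=CC[C@@]1(C)CCC[C@@]1(C)C(=O)O | intermediate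
12 | (1R,2R)-2-(2-hydroxypent-4-yn-1-yl)-1,2-dimethylcyclopentane-1-carboxylic acid (carbinol epimers) | C#CCC(O)C[C@@]1(C)CCC[C@@]1(C)C(=O)O | intermediate (not isolated)
13 | (4aR,7aR)-4a,7a-dimethyl-3-(prop-2-yn-1-yl)hexahydrocyclopenta[c]pyran-1(3H)-one (C3 epimers) | C#CCC1C[C@@]2(C)CCC[C@@]2(C)C(=O)O1 | intermediate
14 | (4aR,7aR)-4a,7a-dimethyl-3-(prop-2-yn-1-yl)octahydrocyclopenta[c]pyran-1-ol (epimer mixture) | C#CCC1C[C@@]2(C)CCC[C@@]2(C)C(O)O1 | intermediate
15 | 1-[(1R,2R)-2-(2-hydroxypent-4-yn-1-yl)-1,2-dimethylcyclopentyl]but-3-en-1-ol (carbinol epimers) | C#CCC(O)C[C@@]1(C)CCC[C@@]1(C)C(O)CC=C | intermediate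
16 | 4-methoxy-3-methylphenol | COc1ccc(O)cc1C | starting material
17 | triisopropyl(4-methoxy-3-methylphenoxy)silane | COc1ccc(O[Si](C(C)C)(C(C)C)C(C)C)cc1C | intermediate
18 | [2-methoxy-3-methyl-5-(triisopropylsilyloxy)phenyl]lithium | COc1c([Li])cc(O[Si](C(C)C)(C(C)C)C(C)C)cc1C | intermediate (not isolated)
19 | [2-methoxy-3-methyl-5-(triisopropylsilyloxy)phenyl]methanol | COc1c(CO)cc(O[Si](C(C)C)(C(C)C)C(C)C)cc1C | intermediate
20 | [3-(chloromethyl)-4-methoxy-5-methylphenoxy]triisopropylsilane | COc1c(CCl)cc(O[Si](C(C)C)(C(C)C)C(C)C)cc1C | intermediate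
21 | (E)-alkenyl(dimethyl)alane from syn-methylalumination of 15, both hydroxyl groups as dimethylaluminium alkoxides | C[Al](C)/C=C(\C)CC(O[Al](C)C)C[C@@]1(C)CCC[C@@]1(C)C(O[Al](C)C)CC=C | intermediate (not isolated)
22 | 1-[(1R,2R)-2-{(4E)-2-hydroxy-6-[2-methoxy-3-methyl-5-(triisopropylsilyloxy)phenyl]-4-methylhex-4-en-1-yl}-1,2-dimethylcyclopentyl]but-3-en-1-ol (carbinol epimers) | COc1c(C)cc(O[Si](C(C)C)(C(C)C)C(C)C)cc1C/C=C(\C)CC(O)C[C@@]1(C)CCC[C@@]1(C)C(O)CC=C | intermediate
23 | 1-[(1R,2R)-2-{(4E)-2-hydroxy-6-[2-methoxy-3-methyl-5-(triisopropylsilyloxy)phenyl]-4-methylhex-4-en-1-yl}-1,2-dimethylcyclopentyl]-4-methylpent-3-en-1-ol (carbinol epimers) | COc1c(C)cc(O[Si](C(C)C)(C(C)C)C(C)C)cc1C/C=C(\C)CC(O)C[C@@]1(C)CCC[C@@]1(C)C(O)CC=C(C)C | intermediate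
24 | (4E)-1-[(1R,2R)-1,2-dimethyl-2-(4-methylpent-3-enoyl)cyclopentyl]-6-[2-methoxy-3-methyl-5-(triisopropylsilyloxy)phenyl]-4-methylhex-4-en-2-one | COc1c(C)cc(O[Si](C(C)C)(C(C)C)C(C)C)cc1C/C=C(\C)CC(=O)C[C@@]1(C)CCC[C@@]1(C)C(=O)CC=C(C)C | intermediate
25 | (4E)-1-[(1R,2R)-1,2-dimethyl-2-(4-methylpent-3-enoyl)cyclopentyl]-6-(5-hydroxy-2-methoxy-3-methylphenyl)-4-methylhex-4-en-2-one | COc1c(C)cc(O)cc1C/C=C(\C)CC(=O)C[C@@]1(C)CCC[C@@]1(C)C(=O)CC=C(C)C | target

**Step count and risks**

Total steps: 18. Longest linear sequence: 15 steps (steps 1–11 and 15–18); the aryl part takes 3 steps (12–14).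

Steps most likely to fail:

Step 4. Capture of the primary radical by the silylalkyne may be too slow, so that catalyst decay, hydrogen abstraction from the solvent, scission of the ring-fusion bond with ring enlargement, or 1,5-hydrogen transfer to the vinyl radical take over; closure onto the fully substituted enolate carbon may also be retarded by crowding. The fallback sets out from 2 and returns at 8. O-Alkylation of 2 with tributyl(iodomethyl)stannane (KH, THF) would give tributyl({[(1S)-2,3-dimethylcyclopent-2-en-1-yl]oxy}methyl)stannane F1. Tin–lithium exchange (n-BuLi, THF, −78 °C) should trigger a Still–Wittig [2,3] rearrangement that carries the CH2OH carbon suprafacially to the distal alkene carbon, giving [(1R)-1,2-dimethylcyclopent-2-en-1-yl]methanol F2 with the quaternary centre in place. Hydroboration and oxidation (BH3·THF; then H2O2, NaOH) would give (3R)-3-(hydroxymethyl)-2,3-dimethylcyclopentan-1-ol F3, and Dess–Martin oxidation of both hydroxyl groups would give (1R)-1,2-dimethyl-3-oxocyclopentane-1-carbaldehyde F4. Treatment of F4 with NaH and vinyltriphenylphosphonium bromide in THF (Michael addition of the more substituted ketone enolate, then intramolecular Wittig reaction with the aldehyde) should form the same two ring bonds and give cis-fused (3aS,6aR)-3a,6a-dimethyl-3,3a,6,6a-tetrahydropentalen-1(2H)-one F5. Hydrogenation (H2, 10% Pd/C, EtOAc) then gives 8.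

Step 15. Transfer of the alkenyl group from aluminium to palladium may be sluggish in the presence of two aluminium alkoxides, with homocoupling or reduction of the benzylic chloride and protonolysis of the alkenylalane as competing processes. The fallback sets out from 15 and returns at 22, with the polarity of the coupling reversed. The alkenylalane 21 is quenched with iodine (THF, −30 °C) to give 1-[(1R,2R)-2-[(4E)-2-hydroxy-5-iodo-4-methylpent-4-en-1-yl]-1,2-dimethylcyclopentyl]but-3-en-1-ol F6. Chloride 20 is converted with zinc dust and LiCl in THF into [2-methoxy-3-methyl-5-(triisopropylsilyloxy)benzyl]zinc chloride F7. Negishi coupling of F6 with excess F7 (Pd(PPh3)4, THF, 40 °C) should give 22.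

Step 1. Facial selectivity of hydride delivery may be poor because the two flanks of the tetrasubstituted enone differ only moderately in size. The fallback sets out from 1 and returns at 2. Luche reduction (NaBH4, CeCl3·7H2O, MeOH, 0 °C) would give racemic 2,3-dimethylcyclopent-2-en-1-ol F8. Lipase-catalysed acylation (immobilised Candida antarctica lipase B, vinyl acetate, MTBE, rt) is expected to acetylate the (R)-enantiomer to (1R)-2,3-dimethylcyclopent-2-en-1-yl acetate F9 and leave the (S)-alcohol 2, which is separated by chromatography.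

**Further compounds**

F1 | step 4 | tributyl({[(1S)-2,3-dimethylcyclopent-2-en-1-yl]oxy}methyl)stannane | CCCC[Sn](CCCC)(CCCC)CO[C@H]1CCC(C)=C1C
F2 | step 4 | [(1R)-1,2-dimethylcyclopent-2-en-1-yl]methanol | OC[C@]1(C)CCC=C1C
F3 | step 4 | (3R)-3-(hydroxymethyl)-2,3-dimethylcyclopentan-1-ol (mixture at C1 and C2) | OC[C@]1(C)CCC(O)C1C
F4 | step 4 | (1R)-1,2-dimethyl-3-oxocyclopentane-1-carbaldehyde (C2 epimers) | O=C[C@]1(C)CCC(=O)C1C
F5 | step 4 | (3aS,6aR)-3a,6a-dimethyl-3,3a,6,6a-tetrahydropentalen-1(2H)-one | C1C[C@@]2(C)C=CC[C@@]2(C)C1=O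
F6 | step 15 | 1-[(1R,2R)-2-[(4E)-2-hydroxy-5-iodo-4-methylpent-4-en-1-yl]-1,2-dimethylcyclopentyl]but-3-en-1-ol (carbinol epimers) | I/C=C(\C)CC(O)C[C@@]1(C)CCC[C@@]1(C)C(O)CC=C
F7 | step 15 | [2-methoxy-3-methyl-5-(triisopropylsilyloxy)benzyl]zinc chloride | COc1c(C[Zn]Cl)cc(O[Si](C(C)C)(C(C)C)C(C)C)cc1C
F8 | step 1 | racemic 2,3-dimethylcyclopent-2-en-1-ol | OC1CCC(C)=C1C
F9 | step 1 | (1R)-2,3-dimethylcyclopent-2-en-1-yl acetate | CC(=O)O[C@@H]1CCC(C)=C1C
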